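**Plan**

1. Retrosynthesis: after the two silyl ethers, ring C is cut at C4–C4a (aryl anion at C4a onto a C4 N-methoxy-N-methylamide) and then at O1–C2 (phenol plus benzylic alcohol).
2. Enabling feature: the C4 carbonyl sits on C4a, the ring A carbon ortho to O1, so a bromine at C4a can become an aryllithium that reaches an acyl carbon tethered through O1–C2–C3.
3. Ring A: the C6–prenyl and C8–prenyl bonds are cut as two [3,3] shifts from the C7 oxygen of 4-bromoresorcinol, whose bromine marks C4a and whose second oxygen (O1) is masked as a methoxymethyl ether.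
4. Side chain: C2–C3 is cut to methyl 4-hydroxybenzoate (ring B and C2) and N-methoxy-N-methylacetamide (C3 and C4).
5. Forward: ring A is prenylated twice, the ring B chain is joined through O1–C2, ring C closes last by C4–C4a formation, and desilylation ends the route.
6. Stereochemistry: C2 is the only stereocentre; asymmetric transfer hydrogenation sets an (R)-carbinol, the etherification inverts it to (S), and no later step touches it.

Key step: step 12

Assumption: with a hindered electrophile, 4-bromoresorcinol reacts first at the hydroxyl para to bromine, the only one without an ortho substituent; atom labels follow flavanone numbering (ring A benzo, ring B 4-hydroxyphenyl, ring C pyranone).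

**Route**

Step 1
Reactants: 1 4-bromoresorcinol; 2 3-chloro-3-methylbut-1-yne
Product: 3 2-bromo-5-[(2-methylbut-3-yn-2-yl)oxy]phenol
Conditions: 2 (1.05 equiv), DBU, CuCl2·2H2O (cat.), MeCN, −5 to 0 °C
Reagents that add atoms: none
Why: The copper-catalysed propargylic etherification of phenols with a tertiary propargylic chloride should occur at the unhindered hydroxyl para to bromine, because the other hydroxyl is flanked by the halogen and is the weaker nucleophile.

Step 2
Reactants: 3 2-bromo-5-[(2-methylbut-3-yn-2-yl)oxy]phenol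
Product: 4 1-bromo-2-(methoxymethoxy)-4-[(2-methylbut-3-yn-2-yl)oxy]benzene
Conditions: MOMCl, i-Pr2NEt, CH2Cl2, 0 °C to rt
Reagents that add atoms: chloromethyl methyl ether (MOMCl), COCCl
Why: O-Alkylation of the remaining phenol masks O1 as a methoxymethyl acetal, which tolerates base, hydrogenation and heat and is later removed by mild acid.

Step 3
Reactants: 4 1-bromo-2-(methoxymethoxy)-4-[(2-methylbut-3-yn-2-yl)oxy]benzene
Product: 6 4-bromo-5-(methoxymethoxy)-2-(3-methylbut-2-enyl)phenol, via allyl ether 5 (not isolated)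
Conditions: H2 (1 atm), Pd/CaCO3 poisoned with Pb(OAc)2 (Lindlar catalyst), quinoline, PhMe, rt; filtration through Celite; then 110 °C
Reagents that add atoms: none
Why: Lindlar semihydrogenation stops at the terminal alkene and spares the aryl bromide, and the aryl 1,1-dimethylallyl ether 5 then undergoes an aromatic Claisen rearrangement ([3,3] shift with allyl inversion) that places a prenyl group on an ortho carbon, preferentially the one remote from the methoxymethoxy group; the minor isomer prenylated between the two oxygens may be carried along, since the second cycle converts both into 9.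

Step 4
Reactants: 6 4-bromo-5-(methoxymethoxy)-2-(3-methylbut-2-enyl)phenol; 2 3-chloro-3-methylbut-1-yne
Product: 7 1-bromo-2-(methoxymethoxy)-5-(3-methylbut-2-enyl)-4-[(2-methylbut-3-yn-2-yl)oxy]benzene
Conditions: 2 (1.2 equiv), DBU, CuCl2·2H2O (cat.), MeCN, 0 °C
Reagents that add atoms: none
Why: The same copper-catalysed propargylic etherification now meets a single free phenol, and an ortho-alkyl group is tolerated in this reaction.

Step 5
Reactants: 7 1-bromo-2-(methoxymethoxy)-5-(3-methylbut-2-enyl)-4-[(2-methylbut-3-yn-2-yl)oxy]benzene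
Product: 9 4-bromo-3-(methoxymethoxy)-2,6-bis(3-methylbut-2-enyl)phenol, via allyl ether 8 (not isolated)
Conditions: H2 (1 atm), Pd/CaCO3 poisoned with Pb(OAc)2 (Lindlar catalyst), quinoline, PhMe, rt; filtration through Celite; then 110 °C
Reagents that add atoms: none
Why: Semihydrogenation followed by a second aromatic Claisen rearrangement should deliver the prenyl group to the one remaining ortho carbon, the para carbon being blocked by bromine and the existing trisubstituted alkene being inert to the poisoned catalyst.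

Step 6
Reactants: 9 4-bromo-3-(methoxymethoxy)-2,6-bis(3-methylbut-2-enyl)phenol
Product: 10 [4-bromo-3-(methoxymethoxy)-2,6-bis(3-methylbut-2-enyl)phenoxy]triisopropylsilane
Conditions: NaH, THF/DMF, 0 °C; TIPSCl, 0 °C to rt
Reagents that add atoms: chlorotriisopropylsilane (TIPSCl), CC(C)[Si](Cl)(C(C)C)C(C)C
Why: O-Silylation of the sodium phenoxide overcomes the hindrance of the two ortho prenyl groups and avoids a silyl triflate, which could attack the methoxymethyl acetal.

Step 7
Reactants: 10 [4-bromo-3-(methoxymethoxy)-2,6-bis(3-methylbut-2-enyl)phenoxy]triisopropylsilane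
Product: 11 2-bromo-4,6-bis(3-methylbut-2-enyl)-5-(triisopropylsilyloxy)phenol
Conditions: HCl (ca. 0.5 M) in MeOH/THF, rt
Reagents that add atoms: none
Why: Acid-catalysed acetal exchange with methanol cleaves the aryl methoxymethyl ether, while the doubly flanked aryl triisopropylsilyl ether and the prenyl groups should survive dilute acid at room temperature.

Step 8
Reactants: 12 methyl 4-hydroxybenzoate
Product: 13 methyl 4-(triisopropylsilyloxy)benzoate
Conditions: TIPSCl, imidazole, DMF, rt
Reagents that add atoms: chlorotriisopropylsilane (TIPSCl), CC(C)[Si](Cl)(C(C)C)C(C)C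
Why: Standard imidazole-mediated O-silylation of an unhindered, acidic phenol.

Step 9
Reactants: 13 methyl 4-(triisopropylsilyloxy)benzoate; 14 N-methoxy-N-methylacetamide
Product: 15 N-methoxy-N-methyl-3-oxo-3-[4-(triisopropylsilyloxy)phenyl]propanamide
Conditions: 14 (2.2 equiv), LiN(i-Pr)2 (2.2 equiv), THF, −78 °C; then 13, −78 to −20 °C; AcOH
Reagents that add atoms: none
Why: Crossed Claisen condensation of the lithium amide enolate with the non-enolisable benzoate forms C2–C3, the second equivalent of enolate deprotonating the beta-keto amide and so shielding it from further attack.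

Step 10
Reactants: 15 N-methoxy-N-methyl-3-oxo-3-[4-(triisopropylsilyloxy)phenyl]propanamide
Product: 16 (3R)-3-hydroxy-N-methoxy-N-methyl-3-[4-(triisopropylsilyloxy)phenyl]propanamide
Conditions: RuCl[(R,R)-TsDPEN](p-cymene) (1 mol%), HCO2H/Et3N (5:2), CH2Cl2, 30 °C
Reagents that add atoms: none
Why: Noyori-type asymmetric transfer hydrogenation of an aryl ketone, in which the (R,R)-diamine catalyst differentiates the aryl and CH2 flanks and should deliver hydride to the face that gives the (R)-carbinol, in the same sense as for simple aryl alkyl ketones.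

Step 11
Reactants: 11 2-bromo-4,6-bis(3-methylbut-2-enyl)-5-(triisopropylsilyloxy)phenol; 16 (3R)-3-hydroxy-N-methoxy-N-methyl-3-[4-(triisopropylsilyloxy)phenyl]propanamide
Product: 17 (3S)-3-[2-bromo-4,6-bis(3-methylbut-2-enyl)-5-(triisopropylsilyloxy)phenoxy]-N-methoxy-N-methyl-3-[4-(triisopropylsilyloxy)phenyl]propanamide
Conditions: PPh3, DIAD, PhMe (ca. 1 M), sonication, 0 °C to rt
Reagents that add atoms: none
Why: Mitsunobu etherification, in which the acidic ortho-bromophenol displaces the oxyphosphonium of the secondary benzylic alcohol by SN2 with clean inversion, turning the (R)-carbinol into the (S)-aryl ether; the non-polar solvent and high concentration are chosen to suppress ionisation and to help the hindered phenol.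

Step 12
Reactants: 17 (3S)-3-[2-bromo-4,6-bis(3-methylbut-2-enyl)-5-(triisopropylsilyloxy)phenoxy]-N-methoxy-N-methyl-3-[4-(triisopropylsilyloxy)phenyl]propanamide
Product: 20 (2S)-6,8-bis(3-methylbut-2-enyl)-7-(triisopropylsilyloxy)-2-[4-(triisopropylsilyloxy)phenyl]chroman-4-one, via aryllithium 18 (not isolated), via lithium hemiaminal alkoxide 19 (not isolated)
Conditions: t-BuLi (2.1 equiv), THF, −100 °C, then −78 °C; AcOH, −78 °C to rt
Reagents that add atoms: none
Why: t-BuLi exchanges the C4a bromine (the second equivalent destroys the t-BuBr formed), and aryllithium 18 adds to the tethered N-methoxy-N-methylamide carbonyl to give the five-membered lithium chelate 19, which collapses to ketone 20 only on the acidic quench. The closest known reaction type is the Parham cyclisation of ortho-bromoaryl ethers carrying tethered N-methoxy-N-methylamides, which gives benzo-fused ketones including 2-substituted chroman-4-ones. Ring C closes in a 6-exo-trig mode, and C4–C4a is the only skeletal bond formed. No stereocentre is created, and C2 keeps its S configuration because 19 holds C4 at the tetrahedral level, so that no C3 enolate and hence no retro-oxa-Michael opening can arise before the quench. The selectivity needed is exchange over deprotonation at C3 (which would expel the phenoxide) and over attack of t-BuLi on the amide; it should be secured by the intrinsically fast bromine–lithium exchange at very low temperature, by the absence of any site more acidic than the amide alpha-CH2, and by the proximity of the amide to the aryllithium. The prenyl groups, the silyl ethers and the benzylic ether are inert to these anionic conditions, whereas an acid-mediated acylation would cyclise the prenyl groups onto the neighbouring oxygens.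

Step 13
Reactants: 20 (2S)-6,8-bis(3-methylbut-2-enyl)-7-(triisopropylsilyloxy)-2-[4-(triisopropylsilyloxy)phenyl]chroman-4-one
Product: 21 (2S)-7-hydroxy-2-(4-hydroxyphenyl)-6,8-bis(3-methylbut-2-enyl)chroman-4-one
Conditions: Bu4NF (3 equiv), AcOH (3 equiv), THF, 0 °C to rt
Reagents that add atoms: none
Why: Fluoride-mediated desilylation of both aryl silyl ethers, buffered with acetic acid so that the liberated phenoxides are protonated at once and base-induced ring opening of the flavanone to the chalcone (which would racemise C2) is avoided.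

**Compound list**

1 | 4-bromoresorcinol | Oc1ccc(Br)c(O)c1 | starting material
2 | 3-chloro-3-methylbut-1-yne | CC(C)(Cl)C#C | starting material
3 | 2-bromo-5-[(2-methylbut-3-yn-2-yl)oxy]phenol | Oc1cc(OC(C)(C)C#C)ccc1Br | intermediate
4 | 1-bromo-2-(methoxymethoxy)-4-[(2-methylbut-3-yn-2-yl)oxy]benzene | COCOc1cc(OC(C)(C)C#C)ccc1Br | intermediate
5 | 1-bromo-2-(methoxymethoxy)-4-[(2-methylbut-3-en-2-yl)oxy]benzene | COCOc1cc(OC(C)(C)C=C)ccc1Br | intermediate (not isolated)
6 | 4-bromo-5-(methoxymethoxy)-2-(3-methylbut-2-enyl)phenol | Oc1cc(OCOC)c(Br)cc1CC=C(C)C | intermediate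
7 | 1-bromo-2-(methoxymethoxy)-5-(3-methylbut-2-enyl)-4-[(2-methylbut-3-yn-2-yl)oxy]benzene | COCOc1cc(OC(C)(C)C#C)c(CC=C(C)C)cc1Br | intermediate
8 | 1-bromo-2-(methoxymethoxy)-5-(3-methylbut-2-enyl)-4-[(2-methylbut-3-en-2-yl)oxy]benzene | COCOc1cc(OC(C)(C)C=C)c(CC=C(C)C)cc1Br | intermediate (not isolated)
9 | 4-bromo-3-(methoxymethoxy)-2,6-bis(3-methylbut-2-enyl)phenol | Oc1c(CC=C(C)C)cc(Br)c(OCOC)c1CC=C(C)C | intermediate
10 | [4-bromo-3-(methoxymethoxy)-2,6-bis(3-methylbut-2-enyl)phenoxy]triisopropylsilane | COCOc1c(Br)cc(CC=C(C)C)c(O[Si](C(C)C)(C(C)C)C(C)C)c1CC=C(C)C | intermediate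
11 | 2-bromo-4,6-bis(3-methylbut-2-enyl)-5-(triisopropylsilyloxy)phenol | Oc1c(Br)cc(CC=C(C)C)c(O[Si](C(C)C)(C(C)C)C(C)C)c1CC=C(C)C | intermediate
12 | methyl 4-hydroxybenzoate | COC(=O)c1ccc(O)cc1 | starting material
13 | methyl 4-(triisopropylsilyloxy)benzoate | COC(=O)c1ccc(O[Si](C(C)C)(C(C)C)C(C)C)cc1 | intermediate
14 | N-methoxy-N-methylacetamide | CC(=O)N(C)OC | starting material
15 | N-methoxy-N-methyl-3-oxo-3-[4-(triisopropylsilyloxy)phenyl]propanamide | CON(C)C(=O)CC(=O)c1ccc(O[Si](C(C)C)(C(C)C)C(C)C)cc1 | intermediate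
16 | (3R)-3-hydroxy-N-methoxy-N-methyl-3-[4-(triisopropylsilyloxy)phenyl]propanamide | CON(C)C(=O)C[C@@H](O)c1ccc(O[Si](C(C)C)(C(C)C)C(C)C)cc1 | intermediate
17 | (3S)-3-[2-bromo-4,6-bis(3-methylbut-2-enyl)-5-(triisopropylsilyloxy)phenoxy]-N-methoxy-N-methyl-3-[4-(triisopropylsilyloxy)phenyl]propanamide | CON(C)C(=O)C[C@@H](c1ccc(O[Si](C(C)C)(C(C)C)C(C)C)cc1)Oc1c(Br)cc(CC=C(C)C)c(O[Si](C(C)C)(C(C)C)C(C)C)c1CC=C(C)C | intermediate
18 | aryllithium from 17 (lithium in place of bromine at C4a) | CON(C)C(=O)C[C@@H](c1ccc(O[Si](C(C)C)(C(C)C)C(C)C)cc1)Oc1c([Li])cc(CC=C(C)C)c(O[Si](C(C)C)(C(C)C)C(C)C)c1CC=C(C)C | intermediate (not isolated)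
19 | lithium (2S)-4-[methoxy(methyl)amino]-6,8-bis(3-methylbut-2-enyl)-7-(triisopropylsilyloxy)-2-[4-(triisopropylsilyloxy)phenyl]chroman-4-olate (C4 configuration immaterial) | CC(C)=CCc1cc2c(c(CC=C(C)C)c1O[Si](C(C)C)(C(C)C)C(C)C)O[C@H](c1ccc(O[Si](C(C)C)(C(C)C)C(C)C)cc1)CC2([O-])N(C)OC.[Li+] | intermediate (not isolated)
20 | (2S)-6,8-bis(3-methylbut-2-enyl)-7-(triisopropylsilyloxy)-2-[4-(triisopropylsilyloxy)phenyl]chroman-4-one | CC(C)=CCc1cc2c(c(CC=C(C)C)c1O[Si](C(C)C)(C(C)C)C(C)C)O[C@H](c1ccc(O[Si](C(C)C)(C(C)C)C(C)C)cc1)CC2=O | intermediate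
21 | (2S)-7-hydroxy-2-(4-hydroxyphenyl)-6,8-bis(3-methylbut-2-enyl)chroman-4-one | CC(C)=CCc1cc2c(c(CC=C(C)C)c1O)O[C@H](c1ccc(O)cc1)CC2=O | target

**Step count**

Total: 13 steps. Longest linear sequence: 10 steps (steps 1–7, 11, 12, 13 from 4-bromoresorcinol); the side-chain branch (steps 8–10) joins at step 11.

**Steps most likely to fail**

Step 11 (etherification). The coupling may be slow because the phenol carries two ortho substituents. The activated beta-hydroxy amide may dehydrate to the cinnamamide. Partial ionisation at the electron-rich benzylic carbon may erode the enantiomeric purity. The fallback reverses the order of the two bond formations and sets out from 16 and 10.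
- Alcohol 16 is silylated (Et3SiCl, imidazole) to (3R)-N-methoxy-N-methyl-3-(triethylsilyloxy)-3-[4-(triisopropylsilyloxy)phenyl]propanamide F4.
- Bromide 10 is exchanged with t-BuLi at −78 °C to [2-(methoxymethoxy)-3,5-bis(3-methylbut-2-enyl)-4-(triisopropylsilyloxy)phenyl]lithium F5.
- F5 is acylated by F4 to give (3R)-1-[2-(methoxymethoxy)-3,5-bis(3-methylbut-2-enyl)-4-(triisopropylsilyloxy)phenyl]-3-(triethylsilyloxy)-3-[4-(triisopropylsilyloxy)phenyl]propan-1-one F6.
- Dilute methanolic HCl at 0 °C removes the triethylsilyl and methoxymethyl groups to give (3R)-3-hydroxy-1-[2-hydroxy-3,5-bis(3-methylbut-2-enyl)-4-(triisopropylsilyloxy)phenyl]-3-[4-(triisopropylsilyloxy)phenyl]propan-1-one F7.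
- An intramolecular Mitsunobu reaction (PPh3, DIAD, THF) then closes O1–C2 with inversion and comes back to the route at 20, so that step 12 is bypassed as well.

Step 12 (ring closure). Deprotonation at C3, by t-BuLi or by proton transfer to the aryllithium, would be followed by beta-elimination of the phenoxide; addition of t-BuLi to the amide may also compete. The fallback replaces the lithium species by a far less basic magnesium one and sets out from 17.
- A copper-catalysed aromatic Finkelstein reaction (NaI, CuI, trans-N,N'-dimethylcyclohexane-1,2-diamine, dioxane, 110 °C) should give (3S)-3-[2-iodo-4,6-bis(3-methylbut-2-enyl)-5-(triisopropylsilyloxy)phenoxy]-N-methoxy-N-methyl-3-[4-(triisopropylsilyloxy)phenyl]propanamide F8.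
- Iodine–magnesium exchange with i-PrMgCl·LiCl (THF, −40 °C) gives the corresponding arylmagnesium chloride F9.
- On warming to 0 °C, F9 should add to the amide to give the chloromagnesium hemiaminal alkoxide F10, and an acetic acid quench comes back to the route at 20.

Step 1 (first etherification). Regiocontrol between the two hydroxyls may be lost, with etherification at the ortho-bromo hydroxyl or at both oxygens. The fallback differentiates the hydroxyls with a temporary silyl group and sets out from 1.
- TIPSCl and imidazole in DMF should silylate only the unhindered hydroxyl to give 2-bromo-5-(triisopropylsilyloxy)phenol F1.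
- MOMCl and i-Pr2NEt give [4-bromo-3-(methoxymethoxy)phenoxy]triisopropylsilane F2.
- Bu4NF in THF frees 4-bromo-3-(methoxymethoxy)phenol F3.
- F3 is etherified with 2 under the conditions of step 1 and so comes back to the route at 4.

**Further compounds**

F1 | step 1 | 2-bromo-5-(triisopropylsilyloxy)phenol | Oc1cc(O[Si](C(C)C)(C(C)C)C(C)C)ccc1Br
F2 | step 1 | [4-bromo-3-(methoxymethoxy)phenoxy]triisopropylsilane | COCOc1cc(O[Si](C(C)C)(C(C)C)C(C)C)ccc1Br
F3 | step 1 | 4-bromo-3-(methoxymethoxy)phenol | COCOc1cc(O)ccc1Br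
F4 | step 11 | (3R)-N-methoxy-N-methyl-3-(triethylsilyloxy)-3-[4-(triisopropylsilyloxy)phenyl]propanamide | CON(C)C(=O)C[C@@H](O[Si](CC)(CC)CC)c1ccc(O[Si](C(C)C)(C(C)C)C(C)C)cc1
F5 | step 11 | [2-(methoxymethoxy)-3,5-bis(3-methylbut-2-enyl)-4-(triisopropylsilyloxy)phenyl]lithium | COCOc1c([Li])cc(CC=C(C)C)c(O[Si](C(C)C)(C(C)C)C(C)C)c1CC=C(C)C
F6 | step 11 | (3R)-1-[2-(methoxymethoxy)-3,5-bis(3-methylbut-2-enyl)-4-(triisopropylsilyloxy)phenyl]-3-(triethylsilyloxy)-3-[4-(triisopropylsilyloxy)phenyl]propan-1-one | COCOc1c(C(=O)C[C@@H](O[Si](CC)(CC)CC)c2ccc(O[Si](C(C)C)(C(C)C)C(C)C)cc2)cc(CC=C(C)C)c(O[Si](C(C)C)(C(C)C)C(C)C)c1CC=C(C)C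
F7 | step 11 | (3R)-3-hydroxy-1-[2-hydroxy-3,5-bis(3-methylbut-2-enyl)-4-(triisopropylsilyloxy)phenyl]-3-[4-(triisopropylsilyloxy)phenyl]propan-1-one | Oc1c(C(=O)C[C@@H](O)c2ccc(O[Si](C(C)C)(C(C)C)C(C)C)cc2)cc(CC=C(C)C)c(O[Si](C(C)C)(C(C)C)C(C)C)c1CC=C(C)C
F8 | step 12 | (3S)-3-[2-iodo-4,6-bis(3-methylbut-2-enyl)-5-(triisopropylsilyloxy)phenoxy]-N-methoxy-N-methyl-3-[4-(triisopropylsilyloxy)phenyl]propanamide | CON(C)C(=O)C[C@@H](c1ccc(O[Si](C(C)C)(C(C)C)C(C)C)cc1)Oc1c(I)cc(CC=C(C)C)c(O[Si](C(C)C)(C(C)C)C(C)C)c1CC=C(C)C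
F9 | step 12 | arylmagnesium chloride from F8 (MgCl in place of iodine at C4a) | CON(C)C(=O)C[C@@H](c1ccc(O[Si](C(C)C)(C(C)C)C(C)C)cc1)Oc1c([Mg]Cl)cc(CC=C(C)C)c(O[Si](C(C)C)(C(C)C)C(C)C)c1CC=C(C)C
F10 | step 12 | chloromagnesium (2S)-4-[methoxy(methyl)amino]-6,8-bis(3-methylbut-2-enyl)-7-(triisopropylsilyloxy)-2-[4-(triisopropylsilyloxy)phenyl]chroman-4-olate | CC(C)=CCc1cc2c(c(CC=C(C)C)c1O[Si](C(C)C)(C(C)C)C(C)C)O[C@H](c1ccc(O[Si](C(C)C)(C(C)C)C(C)C)cc1)CC2(O[Mg]Cl)N(C)OC
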